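A direct plan would take the natural resin acid (+)-agathic acid A1, which already holds the decalin, the 8(17)-methylene and both carboxyls, mask the acids as the diallyl ester A2, add oxygen to C13 of the enoate under reagent control (epoxidation to A3, reductive opening of the C14–O bond to A4) and unmask. Its weakest steps would be:
- the face-selective oxygenation at C13, because a β,β-dialkyl enoate is a poor acceptor for nucleophilic oxidants and the nearest stereocentre (C9) is three bonds away, so a catalyst alone would have to set C13 on a substrate class without precedent;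
- the masking and unmasking of the two acids, which would add two steps without adding complexity and would have to deal with the hindered axial C19 carboxyl;
- the supply of A1, which is isolated from resin rather than bought as a stock chemical.

The decalin is unfolded completely: the bonds C4–C5 and C9–C10 are cut, leaving an acyclic (E,E)-β-keto ester made from farnesol, whose first isoprene unit already carries C13 as the tertiary carbinol (Sharpless epoxidation, hydride opening). The key step, an oxidative radical bicyclisation with Mn(OAc)3/Cu(OAc)2, closes rings A and B, sets C4, C5, C9 and C10 together and ends at C8 as the 8(17)-methylene. It exploits the 1,5-relationship of C4, C5=C10 and C9=C8 in a chain and the C19 carboxyl on C4, which stabilises the initiating radical. No face-selective oxygenation of a remote enoate and no diterpene from natural sources are needed.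

Key step: step 8

Remark: carbons of the acyclic intermediates carry the labdane numbers of the atoms they become.
Assumption: the non-chelated C4 radical is taken to react, under the control of the (1R,2S,5R) auxiliary, on the face that leads to the 4R,5R,9S,10R series of 17; were the sense reversed, the (1S,2R,5S) auxiliary would be used with no other change.

Step 1
Reactants: 1 (2E,6E)-farnesol; 2 tert-butyl hydroperoxide
Product: 3 (2R,3R)-2,3-epoxyfarnesol
Conditions: Ti(OiPr)4 (5 mol%), D-(−)-diethyl tartrate (6 mol%), 2 (2 equiv, anhydrous in isooctane), 4 Å MS, CH2Cl2, −20 °C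
Reagents that add atoms: tert-butyl hydroperoxide, CC(C)(C)OO
Why: Sharpless asymmetric epoxidation: the allylic hydroxyl binds the titanium tartrate, so only the C2=C3 alkene of the triene reacts, and the D-(−)-tartrate delivers oxygen to the face that gives the (2R,3R) epoxide, whose C3 is the future C13.

Step 2
Reactants: 3 (2R,3R)-2,3-epoxyfarnesol
Product: 4 (3R,6E)-3,7,11-trimethyldodeca-6,10-diene-1,3-diol
Conditions: NaAlH2(OCH2CH2OMe)2 (1.5 equiv), THF, 0 °C to rt; aq. Rochelle salt
Reagents that add atoms: none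
Why: Directed hydride opening of a 2,3-epoxy alcohol: the aluminium alkoxide at O1 delivers hydride to C2, so the 1,3-diol forms and the C3–O bond, and with it the R configuration, is untouched.

Step 3
Reactants: 4 (3R,6E)-3,7,11-trimethyldodeca-6,10-diene-1,3-diol; 5 di-tert-butylsilyl bis(trifluoromethanesulfonate)
Product: 6 (4R)-2,2-di-tert-butyl-4-[(3E)-4,8-dimethylnona-3,7-dien-1-yl]-4-methyl-1,3,2-dioxasilinane
Conditions: 5 (1.1 equiv), 2,6-lutidine (3 equiv), CH2Cl2, 0 °C to rt
Reagents that add atoms: di-tert-butylsilyl bis(trifluoromethanesulfonate), CC(C)(C)[Si](OS(=O)(=O)C(F)(F)F)(OS(=O)(=O)C(F)(F)F)C(C)(C)C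
Why: Silylene protection of a 1,3-diol: the ditriflate silylates even the tertiary hydroxyl, and the six-membered dioxasilinane masks O13 and O15 with one group that should tolerate base, hydride, AcOH and radical conditions and falls to fluoride.

Step 4
Reactants: 6 (4R)-2,2-di-tert-butyl-4-[(3E)-4,8-dimethylnona-3,7-dien-1-yl]-4-methyl-1,3,2-dioxasilinane; 2 tert-butyl hydroperoxide
Product: 7 (2E,6E)-9-[(4R)-2,2-di-tert-butyl-4-methyl-1,3,2-dioxasilinan-4-yl]-2,6-dimethylnona-2,6-dien-1-ol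
Conditions: SeO2 (10 mol%), salicylic acid (10 mol%), 2 (70% aq., 3 equiv), CH2Cl2, rt, run to partial conversion; unreacted 6 recycled
Reagents that add atoms: tert-butyl hydroperoxide, CC(C)(C)OO (oxygen relayed through SeO2)
Why: Catalytic SeO2 allylic oxidation (ene reaction, then [2,3]-sigmatropic shift): polyprenyl chains react first at the terminal trisubstituted alkene and at its (E)-methyl group, which gives the (E)-allylic alcohol and thereby the C1–C10=C5 geometry that the trans ring fusion needs.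

Step 5
Reactants: 7 (2E,6E)-9-[(4R)-2,2-di-tert-butyl-4-methyl-1,3,2-dioxasilinan-4-yl]-2,6-dimethylnona-2,6-dien-1-ol; 8 carbon tetrabromide
Product: 9 (4R)-4-[(3E,7E)-9-bromo-4,8-dimethylnona-3,7-dien-1-yl]-2,2-di-tert-butyl-4-methyl-1,3,2-dioxasilinane
Conditions: 8 (1.3 equiv), PPh3 (1.3 equiv), 2,6-lutidine (0.2 equiv), CH2Cl2, −20 to 0 °C; used crude
Reagents that add atoms: carbon tetrabromide, BrC(Br)(Br)Br
Why: Appel bromination: SN2 displacement at the primary allylic carbon under near-neutral conditions should give the bromide without allylic transposition and without touching the silylene.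

Step 6
Reactants: 10 (1R,2S,5R)-8-phenylmenthol [(−)-8-phenylmenthol]; 11 ethyl 2-methyl-3-oxobutanoate
Product: 12 (1R,2S,5R)-8-phenylmenthyl 2-methyl-3-oxobutanoate (epimers at C2)
Conditions: 11 (3 equiv), DMAP (0.3 equiv), toluene, reflux through 4 Å MS (EtOH removed)
Reagents that add atoms: ethyl 2-methyl-3-oxobutanoate, CCOC(=O)C(C)C(C)=O
Why: DMAP-catalysed transesterification of a β-keto ester through its acylketene, which the hindered secondary alcohol traps; the C2 epimers do not matter because this carbon becomes the planar radical centre C4.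

Step 7
Reactants: 12 (1R,2S,5R)-8-phenylmenthyl 2-methyl-3-oxobutanoate; 9 (4R)-4-[(3E,7E)-9-bromo-4,8-dimethylnona-3,7-dien-1-yl]-2,2-di-tert-butyl-4-methyl-1,3,2-dioxasilinane
Product: 14 (1R,2S,5R)-8-phenylmenthyl (6E,10E)-13-[(4R)-2,2-di-tert-butyl-4-methyl-1,3,2-dioxasilinan-4-yl]-2,6,10-trimethyl-3-oxotrideca-6,10-dienoate (epimers at C2), via keto ester dianion 13 (not isolated)
Conditions: 12 (1.2 equiv), NaH (1.25 equiv), THF, 0 °C; n-BuLi (1.2 equiv), 0 °C; 9 (1.0 equiv), 0 °C; aq. NH4Cl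
Reagents that add atoms: 12 as its dianion, CC(=O)C(C)C(=O)O[C@@H]1C[C@H](C)CC[C@H]1C(C)(C)c1ccccc1
Why: γ-Alkylation of a β-keto ester dianion: the more basic terminal carbanion displaces the allylic bromide (SN2), joining C2 to C1 and leaving the α-hydrogen at C4 for the later enolisation.

Step 8
Reactants: 14 (1R,2S,5R)-8-phenylmenthyl (6E,10E)-13-[(4R)-2,2-di-tert-butyl-4-methyl-1,3,2-dioxasilinan-4-yl]-2,6,10-trimethyl-3-oxotrideca-6,10-dienoate
Product: 17 (1R,2S,5R)-8-phenylmenthyl (4R,5R,9S,10R,13R)-13,15-(di-tert-butylsilanediyldioxy)-3-oxolabd-8(17)-en-19-oate, via C4 radical 15 (not isolated), via C8 radical 16 (not isolated)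
Conditions: Mn(OAc)3·2H2O (2.2 equiv), Cu(OAc)2·H2O (1.0 equiv), degassed AcOH, 25–35 °C, Ar
Reagents that add atoms: none
Why: Rate-limiting enolisation of the 2-methyl β-keto ester and one-electron oxidation by trivalent manganese give the free tertiary C4 radical 15, which adds to C5 of the electron-rich (E)-C5=C10 alkene; the resulting tertiary C10 radical adds to C9 of the (E)-C8=C9 alkene, and the tertiary C8 radical 16 is oxidised by divalent copper through an alkylcopper intermediate that loses a C17 hydrogen, the least hindered β-hydrogen, to give the 8(17)-methylene. The closest known reaction type is the Mn(OAc)3/Cu(OAc)2 oxidative free-radical polycyclisation of 2-methyl-3-oxo polyenoates to trans-fused 3-oxo-4-carboalkoxydecalins that end in an exocyclic alkene, a reaction class in which 8-phenylmenthyl esters serve as auxiliaries. Ring A closes 6-endo-trig (C4–C5 bond) and ring B closes 6-endo-trig (C9–C10 bond), in each case because attack at the CH terminus of a trisubstituted alkene gives a tertiary radical, whereas 5-exo attack would have to occur at a fully substituted carbon. Chair–chair folding of the E,E-diene sets the relative configuration: H5 anti to the C20 methyl (trans fusion), C11 equatorial at C9 with H9 anti to C20, and at C4 the ester axial and cis to C20, because the planar radical reacts with its C18 methyl eclipsing the C3 oxygen and its ester eclipsing C2. The absolute configuration is decided in the first C–C bond formation by the auxiliary, whose phenyl ring stacks over one face of the ester and radical plane so that C5 bonds to the open face of C4, while C13 is too remote to take part. The step needs loss of a C17 hydrogen in preference to H7 or H9 (favoured by the copper-mediated elimination), a blocked C13 oxygen (a free hydroxyl would trap C8 as the 8,13-ether, which the AcOH-stable silylene prevents) and no further oxidation of the product (secured by the quaternary C4).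

Step 9
Reactants: 17 (1R,2S,5R)-8-phenylmenthyl (4R,5R,9S,10R,13R)-13,15-(di-tert-butylsilanediyldioxy)-3-oxolabd-8(17)-en-19-oate
Product: 18 (3S,4S,5R,9S,10R,13R)-13,15-(di-tert-butylsilanediyldioxy)labd-8(17)-ene-3,19-diol (3β-hydroxyl)
Conditions: LiAlH4 (3 equiv), THF, 0 to 40 °C; H2O/NaOH work-up; 10 recovered; any minor decalin diastereomer removed by chromatography here or at 17
Reagents that add atoms: none
Why: LiAlH4 reduction: hydride should attack the C3 ketone axially from the α face (the β face carries the axial ester and C20) to give the equatorial 3β-alkoxide, which assists hydride delivery to the neighbouring hindered ester and so releases the auxiliary; silylene and alkene are inert.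

Step 10
Reactants: 18 (3S,4S,5R,9S,10R,13R)-13,15-(di-tert-butylsilanediyldioxy)labd-8(17)-ene-3,19-diol; 19 1,1'-thiocarbonyldiimidazole
Product: 20 3β,19-O-thiocarbonyl derivative (cyclic thionocarbonate) of 18
Conditions: 19 (1.5 equiv), DMAP (0.2 equiv), toluene, 80 °C
Reagents that add atoms: 1,1'-thiocarbonyldiimidazole, S=C(n1ccnc1)n1ccnc1
Why: Cyclic thionocarbonate formation: the equatorial 3β-oxygen and the axial C19 oxygen are gauche, so the six-membered 1,3-dioxane-2-thione should close readily, as cyclic derivatives of 3β-hydroxy-4β-hydroxymethyl terpenoids do.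

Step 11
Reactants: 20 3β,19-O-thiocarbonyl derivative of 18
Product: 22 (4S,5R,9S,10R,13R)-13,15-(di-tert-butylsilanediyldioxy)labd-8(17)-en-19-ol, via S-stannyl thiocarbonate 21 (not isolated)
Conditions: Bu3SnH (2 equiv), AIBN (0.2 equiv), toluene, 100 °C; then NaOH (1 M), THF/MeOH, rt
Reagents that add atoms: none
Why: Barton-type radical deoxygenation of a cyclic thionocarbonate: the stannyl radical adds to sulfur and the adduct fragments at the secondary C3–O bond rather than at the primary neopentyl C19–O bond because the secondary radical is the more stable one; hydrogen transfer gives C3H2 and hydrolysis of 21 frees the C19 hydroxyl.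

Step 12
Reactants: 22 (4S,5R,9S,10R,13R)-13,15-(di-tert-butylsilanediyldioxy)labd-8(17)-en-19-ol
Product: 23 (4S,5R,9S,10R,13R)-labd-8(17)-ene-13,15,19-triol
Conditions: HF·pyridine, pyridine, THF, 0 °C to rt
Reagents that add atoms: none
Why: Fluoride cleavage of the silylene: the pyridine-buffered reagent should remove both Si–O bonds without protonating the exocyclic alkene or ionising the tertiary alcohol.

Step 13
Reactants: 23 (4S,5R,9S,10R,13R)-labd-8(17)-ene-13,15,19-triol; 24 sodium chlorite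
Product: 26 (4S,5R,9S,10R,13R)-13-hydroxylabd-8(17)-ene-15,19-dioic acid (target), via dialdehyde 25 (not isolated)
Conditions: Dess–Martin periodinane (2.6 equiv), NaHCO3, CH2Cl2, 0 °C to rt; filter, concentrate; then 24 (6 equiv), NaH2PO4 (6 equiv), 2-methyl-2-butene (20 equiv), t-BuOH/H2O, 0 °C to rt; KHSO4 to pH 3
Reagents that add atoms: sodium chlorite, [Na+].[O-]Cl=O
Why: Dess–Martin oxidation takes both primary alcohols, including the hindered neopentyl C19, to aldehydes while the tertiary C13 hydroxyl cannot react, and Pinnick oxidation of the crude dialdehyde gives the diacid under buffered conditions in which 2-methyl-2-butene scavenges HOCl and protects the 8(17)-alkene; no stereocentre is touched.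

## Compound list
1 | (2E,6E)-farnesol | CC(C)=CCC/C(C)=C/CC/C(C)=C/CO | starting material
2 | tert-butyl hydroperoxide | CC(C)(C)OO | starting material
3 | (2R,3R)-2,3-epoxyfarnesol | CC(C)=CCC/C(C)=C/CC[C@@]1(C)O[C@@H]1CO | intermediate
4 | (3R,6E)-3,7,11-trimethyldodeca-6,10-diene-1,3-diol | CC(C)=CCC/C(C)=C/CC[C@@](C)(O)CCO | intermediate
5 | di-tert-butylsilyl bis(trifluoromethanesulfonate) | CC(C)(C)[Si](OS(=O)(=O)C(F)(F)F)(OS(=O)(=O)C(F)(F)F)C(C)(C)C | starting material
6 | (4R)-2,2-di-tert-butyl-4-[(3E)-4,8-dimethylnona-3,7-dien-1-yl]-4-methyl-1,3,2-dioxasilinane | CC(C)=CCC/C(C)=C/CC[C@@]1(C)O[Si](C(C)(C)C)(C(C)(C)C)OCC1 | intermediate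
7 | (2E,6E)-9-[(4R)-2,2-di-tert-butyl-4-methyl-1,3,2-dioxasilinan-4-yl]-2,6-dimethylnona-2,6-dien-1-ol | OC/C(C)=C/CC/C(C)=C/CC[C@@]1(C)O[Si](C(C)(C)C)(C(C)(C)C)OCC1 | intermediate
8 | carbon tetrabromide | BrC(Br)(Br)Br | starting material
9 | (4R)-4-[(3E,7E)-9-bromo-4,8-dimethylnona-3,7-dien-1-yl]-2,2-di-tert-butyl-4-methyl-1,3,2-dioxasilinane | BrC/C(C)=C/CC/C(C)=C/CC[C@@]1(C)O[Si](C(C)(C)C)(C(C)(C)C)OCC1 | intermediate
10 | (1R,2S,5R)-8-phenylmenthol, (1R,2S,5R)-5-methyl-2-(2-phenylpropan-2-yl)cyclohexan-1-ol | O[C@@H]1C[C@H](C)CC[C@H]1C(C)(C)c1ccccc1 | starting material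
11 | ethyl 2-methyl-3-oxobutanoate | CCOC(=O)C(C)C(C)=O | starting material
12 | (1R,2S,5R)-8-phenylmenthyl 2-methyl-3-oxobutanoate (epimers at C2) | CC(=O)C(C)C(=O)O[C@@H]1C[C@H](C)CC[C@H]1C(C)(C)c1ccccc1 | intermediate
13 | dianion of 12 (sodium/lithium; drawn as the free bis-enolate) | C=C([O-])C(C)=C([O-])O[C@@H]1C[C@H](C)CC[C@H]1C(C)(C)c1ccccc1 | intermediate
14 | (1R,2S,5R)-8-phenylmenthyl (6E,10E)-13-[(4R)-2,2-di-tert-butyl-4-methyl-1,3,2-dioxasilinan-4-yl]-2,6,10-trimethyl-3-oxotrideca-6,10-dienoate (epimers at C2) | CC(C(=O)CC/C(C)=C/CC/C(C)=C/CC[C@@]1(C)O[Si](C(C)(C)C)(C(C)(C)C)OCC1)C(=O)O[C@@H]1C[C@H](C)CC[C@H]1C(C)(C)c1ccccc1 | intermediate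
15 | C4 radical of 14 (tertiary α-keto ester radical) | C[C](C(=O)CC/C(C)=C/CC/C(C)=C/CC[C@@]1(C)O[Si](C(C)(C)C)(C(C)(C)C)OCC1)C(=O)O[C@@H]1C[C@H](C)CC[C@H]1C(C)(C)c1ccccc1 | intermediate
16 | bicyclic C8 radical (4R,5R,9S,10R decalin, radical at C8) | C[C]1CC[C@@H]2[C@](C)(CCC(=O)[C@]2(C)C(=O)O[C@@H]3C[C@H](C)CC[C@H]3C(C)(C)c3ccccc3)[C@H]1CC[C@@]1(C)O[Si](C(C)(C)C)(C(C)(C)C)OCC1 | intermediate
17 | (1R,2S,5R)-8-phenylmenthyl (4R,5R,9S,10R,13R)-13,15-(di-tert-butylsilanediyldioxy)-3-oxolabd-8(17)-en-19-oate | C=C1CC[C@@H]2[C@](C)(CCC(=O)[C@]2(C)C(=O)O[C@@H]3C[C@H](C)CC[C@H]3C(C)(C)c3ccccc3)[C@H]1CC[C@@]1(C)O[Si](C(C)(C)C)(C(C)(C)C)OCC1 | intermediate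
18 | (3S,4S,5R,9S,10R,13R)-13,15-(di-tert-butylsilanediyldioxy)labd-8(17)-ene-3,19-diol | C=C1CC[C@@H]2[C@](C)(CC[C@H](O)[C@]2(C)CO)[C@H]1CC[C@@]1(C)O[Si](C(C)(C)C)(C(C)(C)C)OCC1 | intermediate
19 | 1,1'-thiocarbonyldiimidazole | S=C(n1ccnc1)n1ccnc1 | starting material
20 | 3β,19-O-thiocarbonyl derivative (cyclic thionocarbonate) of 18 | C=C1CC[C@@H]2[C@](C)(CC[C@@H]3OC(=S)OC[C@]23C)[C@H]1CC[C@@]1(C)O[Si](C(C)(C)C)(C(C)(C)C)OCC1 | intermediate
21 | 19-O-[(tributylstannylsulfanyl)carbonyl] derivative of 22 | C=C1CC[C@@H]2[C@](C)(CCC[C@]2(C)COC(=O)S[Sn](CCCC)(CCCC)CCCC)[C@H]1CC[C@@]1(C)O[Si](C(C)(C)C)(C(C)(C)C)OCC1 | intermediate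
22 | (4S,5R,9S,10R,13R)-13,15-(di-tert-butylsilanediyldioxy)labd-8(17)-en-19-ol | C=C1CC[C@@H]2[C@](C)(CCC[C@]2(C)CO)[C@H]1CC[C@@]1(C)O[Si](C(C)(C)C)(C(C)(C)C)OCC1 | intermediate
23 | (4S,5R,9S,10R,13R)-labd-8(17)-ene-13,15,19-triol | C=C1CC[C@@H]2[C@](C)(CCC[C@]2(C)CO)[C@H]1CC[C@@](C)(O)CCO | intermediate
24 | sodium chlorite | [Na+].[O-]Cl=O | starting material
25 | (4S,5R,9S,10R,13R)-13-hydroxylabd-8(17)-ene-15,19-dial | C=C1CC[C@@H]2[C@](C)(CCC[C@]2(C)C=O)[C@H]1CC[C@@](C)(O)CC=O | intermediate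
26 | (4S,5R,9S,10R,13R)-13-hydroxylabd-8(17)-ene-15,19-dioic acid | C=C1CC[C@@H]2[C@](C)(CCC[C@]2(C)C(=O)O)[C@H]1CC[C@@](C)(O)CC(=O)O | target

Total step count: 13. Longest linear sequence: 12 steps (steps 1–5 and 7–13; step 6 prepares the auxiliary ester).

Steps most likely to fail

Step 8. The auxiliary may discriminate the two faces of the non-chelated C4 radical only weakly, or in the sense opposite to the one assumed, and the alkylcopper intermediate may lose H7 or H9 to give endocyclic alkenes (these would be removed on AgNO3-impregnated silica). The fallback moves the facial control to a chelated radical and sets C4 afterwards by alkylation; it sets out from bromide 9 and (1S,2R,5S)-8-phenylmenthol F11 (the enantiomer of 10, because the chelated, α-unsubstituted radical is expected to cyclise with the opposite sense of induction to that of the non-chelated radical 15) and comes back at 18. Auxiliary F11 and 2,2,6-trimethyl-4H-1,3-dioxin-4-one (xylene, 140 °C) would give (1S,2R,5S)-8-phenylmenthyl 3-oxobutanoate F1; its dianion (NaH, then n-BuLi, THF, 0 °C) would be alkylated with 9 to the α-unsubstituted keto ester (1S,2R,5S)-8-phenylmenthyl (6E,10E)-13-[(4R)-2,2-di-tert-butyl-4-methyl-1,3,2-dioxasilinan-4-yl]-6,10-dimethyl-3-oxotrideca-6,10-dienoate F2. Cyclisation with Mn(OAc)3·2H2O and Cu(OAc)2·H2O in the presence of Yb(OTf)3 (CF3CH2OH, −5 °C) would proceed through the ytterbium-chelated radical, on which the phenyl ring shields one face, to the 4-demethyl (1S,2R,5S)-8-phenylmenthyl analogue of 17 (C4–H, keto–enol mixture, 5α-H, 9α-H, 10β-methyl) F3. C-Methylation (K2CO3, MeI, acetone) should then occur on the α face, anti to the axial C20 methyl, leaving the ester axial and giving F12, the (1S,2R,5S)-8-phenylmenthyl analogue of 17, which LiAlH4 would reduce to 18 as in step 9.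

Step 11. The thionocarbonate radical may fragment in part toward the primary C19–O bond or be reduced without fragmentation. The fallback removes the C3 oxygen while it is the only hydroxyl in the molecule; it sets out from 17 and comes back at 22. NaBH4 (MeOH, 0 °C) would reduce 17 to the 3β-hydroxy ester (1R,2S,5R)-8-phenylmenthyl 13,15-(di-tert-butylsilanediyldioxy)-3β-hydroxylabd-8(17)-en-19-oate F4; PhOC(S)Cl/DMAP (MeCN) would give its 3-O-(phenoxythiocarbonyl) derivative F5; Bu3SnH/AIBN (toluene, 100 °C) would give the 3-deoxy ester (1R,2S,5R)-8-phenylmenthyl (4S,5R,9S,10R,13R)-13,15-(di-tert-butylsilanediyldioxy)labd-8(17)-en-19-oate F6; LiAlH4 (THF, reflux) would then release the auxiliary and give 22.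

Step 4. Allylic oxidation may also occur at the internal alkene, run on to the enal or stall at low conversion. The fallback builds the (E)-allylic alcohol by C–C bond formation; it sets out from 6 and comes back at 7. NBS in aqueous THF (0 °C) would convert the terminal alkene selectively into the bromohydrin (6E)-3-bromo-9-[(4R)-2,2-di-tert-butyl-4-methyl-1,3,2-dioxasilinan-4-yl]-2,6-dimethylnon-6-en-2-ol F7, and K2CO3/MeOH would close it to the terminal epoxide (4R)-2,2-di-tert-butyl-4-[(3E)-6-(3,3-dimethyloxiran-2-yl)-4-methylhex-3-en-1-yl]-4-methyl-1,3,2-dioxasilinane F8. HIO4 (aq. THF/Et2O, 0 °C) would cleave F8 to the aldehyde (4E)-7-[(4R)-2,2-di-tert-butyl-4-methyl-1,3,2-dioxasilinan-4-yl]-4-methylhept-4-enal F9. Wittig reaction with Ph3P=C(Me)CO2Et (CH2Cl2, rt) would give ethyl (2E,6E)-9-[(4R)-2,2-di-tert-butyl-4-methyl-1,3,2-dioxasilinan-4-yl]-2,6-dimethylnona-2,6-dienoate F10, and i-Bu2AlH (CH2Cl2, −78 °C) would reduce it to 7.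

Further compounds
F1 | step 8 | (1S,2R,5S)-8-phenylmenthyl 3-oxobutanoate | CC(=O)CC(=O)O[C@H]1C[C@@H](C)CC[C@@H]1C(C)(C)c1ccccc1
F2 | step 8 | (1S,2R,5S)-8-phenylmenthyl (6E,10E)-13-[(4R)-2,2-di-tert-butyl-4-methyl-1,3,2-dioxasilinan-4-yl]-6,10-dimethyl-3-oxotrideca-6,10-dienoate | O=C(CC(=O)O[C@H]1C[C@@H](C)CC[C@@H]1C(C)(C)c1ccccc1)CC/C(C)=C/CC/C(C)=C/CC[C@@]1(C)O[Si](C(C)(C)C)(C(C)(C)C)OCC1
F3 | step 8 | 4-demethyl (1S,2R,5S)-8-phenylmenthyl analogue of 17 (C4–H, keto form drawn, 5α-H, 9α-H, 10β-methyl) | C=C1CC[C@@H]2[C@](C)(CCC(=O)C2C(=O)O[C@H]3C[C@@H](C)CC[C@@H]3C(C)(C)c3ccccc3)[C@H]1CC[C@@]1(C)O[Si](C(C)(C)C)(C(C)(C)C)OCC1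
F4 | step 11 | (1R,2S,5R)-8-phenylmenthyl 13,15-(di-tert-butylsilanediyldioxy)-3β-hydroxylabd-8(17)-en-19-oate | C=C1CC[C@@H]2[C@](C)(CC[C@H](O)[C@]2(C)C(=O)O[C@@H]3C[C@H](C)CC[C@H]3C(C)(C)c3ccccc3)[C@H]1CC[C@@]1(C)O[Si](C(C)(C)C)(C(C)(C)C)OCC1
F5 | step 11 | 3-O-(phenoxythiocarbonyl) derivative of F4 | C=C1CC[C@@H]2[C@](C)(CC[C@H](OC(=S)Oc3ccccc3)[C@]2(C)C(=O)O[C@@H]3C[C@H](C)CC[C@H]3C(C)(C)c3ccccc3)[C@H]1CC[C@@]1(C)O[Si](C(C)(C)C)(C(C)(C)C)OCC1
F6 | step 11 | (1R,2S,5R)-8-phenylmenthyl (4S,5R,9S,10R,13R)-13,15-(di-tert-butylsilanediyldioxy)labd-8(17)-en-19-oate | C=C1CC[C@@H]2[C@](C)(CCC[C@]2(C)C(=O)O[C@@H]3C[C@H](C)CC[C@H]3C(C)(C)c3ccccc3)[C@H]1CC[C@@]1(C)O[Si](C(C)(C)C)(C(C)(C)C)OCC1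
F7 | step 4 | (6E)-3-bromo-9-[(4R)-2,2-di-tert-butyl-4-methyl-1,3,2-dioxasilinan-4-yl]-2,6-dimethylnon-6-en-2-ol (epimers at C3) | CC(C)(O)C(Br)CC/C(C)=C/CC[C@@]1(C)O[Si](C(C)(C)C)(C(C)(C)C)OCC1
F8 | step 4 | (4R)-2,2-di-tert-butyl-4-[(3E)-6-(3,3-dimethyloxiran-2-yl)-4-methylhex-3-en-1-yl]-4-methyl-1,3,2-dioxasilinane (epimers at the oxirane) | CC1(C)OC1CC/C(C)=C/CC[C@@]1(C)O[Si](C(C)(C)C)(C(C)(C)C)OCC1
F9 | step 4 | (4E)-7-[(4R)-2,2-di-tert-butyl-4-methyl-1,3,2-dioxasilinan-4-yl]-4-methylhept-4-enal | O=CCC/C(C)=C/CC[C@@]1(C)O[Si](C(C)(C)C)(C(C)(C)C)OCC1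
F10 | step 4 | ethyl (2E,6E)-9-[(4R)-2,2-di-tert-butyl-4-methyl-1,3,2-dioxasilinan-4-yl]-2,6-dimethylnona-2,6-dienoate | CCOC(=O)/C(C)=C/CC/C(C)=C/CC[C@@]1(C)O[Si](C(C)(C)C)(C(C)(C)C)OCC1
F11 | step 8 | (1S,2R,5S)-8-phenylmenthol [(+)-8-phenylmenthol] | O[C@H]1C[C@@H](C)CC[C@@H]1C(C)(C)c1ccccc1
F12 | step 8 | (1S,2R,5S)-8-phenylmenthyl (4R,5R,9S,10R,13R)-13,15-(di-tert-butylsilanediyldioxy)-3-oxolabd-8(17)-en-19-oate | C=C1CC[C@@H]2[C@](C)(CCC(=O)[C@]2(C)C(=O)O[C@H]3C[C@@H](C)CC[C@@H]3C(C)(C)c3ccccc3)[C@H]1CC[C@@]1(C)O[Si](C(C)(C)C)(C(C)(C)C)OCC1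
A1 | direct plan | (+)-agathic acid, (4S,5R,9S,10R,13E)-labda-8(17),13-diene-15,19-dioic acid | C=C1CC[C@@H]2[C@](C)(CCC[C@]2(C)C(=O)O)[C@H]1CC/C(C)=C/C(=O)O
A2 | direct plan | diallyl agathate | C=C1CC[C@@H]2[C@](C)(CCC[C@]2(C)C(=O)OCC=C)[C@H]1CC/C(C)=C/C(=O)OCC=C
A3 | direct plan | diallyl (13R,14S)-13,14-epoxylabd-8(17)-ene-15,19-dioate | C=C1CC[C@@H]2[C@](C)(CCC[C@]2(C)C(=O)OCC=C)[C@H]1CC[C@@]3(C)O[C@@H]3C(=O)OCC=C
A4 | direct plan | diallyl (13R)-13-hydroxylabd-8(17)-ene-15,19-dioate | C=C1CC[C@@H]2[C@](C)(CCC[C@]2(C)C(=O)OCC=C)[C@H]1CC[C@@](C)(O)CC(=O)OCC=C
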